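1. Feature used (germacrane numbering): O2 and O8 lie on the same face of the ten-membered ring and flank the Z C1=C10 olefin in a 1,5 relationship (C2–C1=C10–C9–C8). One silicon atom can therefore bridge them, and closing C1=C10 becomes closing an eight-membered 1,3-dioxa-2-silacyclooct-5-ene, which can only hold a cis olefin.
2. Target 36 ⇐ C8 esterification with O-silyl Roche acid 34 and desilylation ⇐ 2,8-diol 30 ⇐ silylene-bridged germacranolide 29 ⇐ (ring-closing metathesis, C1=C10) ten-membered cyclic silylene 28.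
3. 28 ⇐ C11 methylenation of silylene lactone 25 ⇐ seco-diol 22 + iPr2SiCl2 23; the C8–C10 arm ⇐ reagent-controlled methallylboration of 4-formyl lactone 17.
4. trans-γ-Lactone (C6, C7) ⇐ Evans syn-aldol/lactonisation of succinate imide 13 with enal 10; 10 (C1–C6, E C4=C5, C2 carbinol) ⇐ zirconium-catalysed methylalumination of enyne 6 ⇐ asymmetric propargylation of acrolein.
5. Order of ring formation: γ-lactone (step 6), ten-membered silylene ring (step 11), then eight-membered siloxane and ten-membered carbocycle together (step 13).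

Key step: step 13

Remark: germacrane numbering (C1–C15) is used for all intermediates, and the (−)-α-pinene-derived Ipc2B reagents of steps 1 and 9 are assumed to add to the aldehyde Re face, as B-allyldiisopinocampheylborane of the same series does. TBS = tert-butyldimethylsilyl.

Step 1
Reactants: 1 acrolein; 2 propargyl bromide
Product: 5 (R)-hex-1-en-5-yn-3-ol, via allenylmagnesium bromide 3 (not isolated), via B-allenyldiisopinocampheylborane 4 (not isolated)
Conditions: 2, Mg, HgCl2 (cat.), Et2O, 0 °C; (+)-Ipc2BOMe (from (−)-α-pinene), −78 °C to rt; 1, Et2O, −78 °C; pH 7 buffer (NaH2PO4/Na2HPO4), 30% H2O2, 0 °C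
Reagents that add atoms: none
Why: Brown-type asymmetric allenylboration (carbonyl propargylation) through a six-membered chair transition state with SE2' transposition of the allenyl group; Re-face addition to acrolein should set C2 as R.

Step 2
Reactants: 5 (R)-hex-1-en-5-yn-3-ol
Product: 6 (R)-tert-butyl(hex-1-en-5-yn-3-yloxy)dimethylsilane
Conditions: TBSCl, imidazole, DMF, 0 °C to rt
Reagents that add atoms: tert-butyldimethylsilyl chloride, CC(C)(C)[Si](C)(C)Cl
Why: Standard silylation of a secondary alcohol, which does not touch the stereocentre and masks O2 for the organometallic steps that follow.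

Step 3
Reactants: 6 (R)-tert-butyl(hex-1-en-5-yn-3-yloxy)dimethylsilane
Product: 9 (R,E)-5-(tert-butyldimethylsilyloxy)-3-methylhepta-2,6-dien-1-ol, via alkenyldimethylalane 7 (not isolated), via lithium alkenylaluminate 8 (not isolated)
Conditions: Me3Al, Cp2ZrCl2 (0.25 equiv), CH2Cl2, 0 °C to rt; n-BuLi, THF, −78 °C; (CH2O)n, −78 °C to rt; aq. potassium sodium tartrate (KNaC4H4O6)
Reagents that add atoms: trimethylaluminium, C[Al](C)C; paraformaldehyde (as formaldehyde), C=O
Why: Negishi zirconium-catalysed carboalumination adds methyl and aluminium syn across the terminal alkyne with methyl on the internal carbon, and the aluminate is hydroxymethylated with retention, so the E C4=C5 olefin and the C15 methyl are fixed while the much slower monosubstituted alkene is left alone.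

Step 4
Reactants: 9 (R,E)-5-(tert-butyldimethylsilyloxy)-3-methylhepta-2,6-dien-1-ol
Product: 10 (R,E)-5-(tert-butyldimethylsilyloxy)-3-methylhepta-2,6-dienal
Conditions: MnO2, CH2Cl2, rt
Reagents that add atoms: none
Why: Chemoselective allylic oxidation with MnO2, which should leave the silyl ether and the olefin geometry unchanged.

Step 5
Reactants: 11 (S)-4-benzyloxazolidin-2-one; 12 methyl 4-chloro-4-oxobutanoate
Product: 13 methyl 4-[(S)-4-benzyl-2-oxooxazolidin-3-yl]-4-oxobutanoate
Conditions: n-BuLi, THF, −78 °C; then 12, −78 to 0 °C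
Reagents that add atoms: none
Why: N-acylation of the lithiated oxazolidinone by the acid chloride, which is far more electrophilic than the methyl ester of the same reagent.

Step 6
Reactants: 13 methyl 4-[(S)-4-benzyl-2-oxooxazolidin-3-yl]-4-oxobutanoate; 10 (R,E)-5-(tert-butyldimethylsilyloxy)-3-methylhepta-2,6-dienal
Product: 15 (S)-4-benzyl-3-[(2R,3S)-2-[(R,E)-4-(tert-butyldimethylsilyloxy)-2-methylhexa-1,5-dien-1-yl]-5-oxotetrahydrofuran-3-carbonyl]oxazolidin-2-one, via syn-aldol hydroxy ester 14 (not isolated)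
Conditions: Bu2BOTf, iPr2NEt, CH2Cl2, −78 to 0 °C; 10, −78 to 0 °C; pH 7 buffer (NaH2PO4/Na2HPO4), MeOH, 30% H2O2, 0 °C; PPTS (cat.), CH2Cl2, rt
Reagents that add atoms: none
Why: Evans syn-aldol reaction of the Z boron enolate (the imide is enolised in preference to the ester) through a Zimmerman–Traxler chair in which the (S)-benzyl group blocks one enolate face, setting C6 (R) and C7 under auxiliary control; the C6 hydroxyl then closes the γ-lactone onto the methyl ester, the syn adduct giving the trans-disubstituted lactone.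

Step 7
Reactants: 15 lactone imide
Product: 16 (4R,5R)-4-(hydroxymethyl)-5-[(R,E)-4-(tert-butyldimethylsilyloxy)-2-methylhexa-1,5-dien-1-yl]dihydrofuran-2(3H)-one
Conditions: NaBH4, THF/H2O (4:1), 0 °C; aq. NH4Cl
Reagents that add atoms: none
Why: Reductive removal of the oxazolidinone auxiliary, the exocyclic imide carbonyl being much more electrophilic than the γ-lactone; the cold, near-neutral quench is chosen to prevent lactone migration to the new primary hydroxyl.

Step 8
Reactants: 16 hydroxymethyl lactone
Product: 17 (2R,3S)-2-[(R,E)-4-(tert-butyldimethylsilyloxy)-2-methylhexa-1,5-dien-1-yl]-5-oxotetrahydrofuran-3-carbaldehyde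
Conditions: Dess–Martin periodinane, NaHCO3, CH2Cl2, 0 °C; used crude
Reagents that add atoms: none
Why: Dess–Martin oxidation under buffered, non-basic conditions, so that C7 is not epimerised and the β-acyloxy aldehyde does not eliminate.

Step 9
Reactants: 17 formyl lactone; 18 3-chloro-2-methylprop-1-ene
Product: 21 (4R,5R)-4-[(R)-1-hydroxy-3-methylbut-3-en-1-yl]-5-[(R,E)-4-(tert-butyldimethylsilyloxy)-2-methylhexa-1,5-dien-1-yl]dihydrofuran-2(3H)-one, via methallylmagnesium chloride 19 (not isolated), via B-methallyldiisopinocampheylborane 20 (not isolated)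
Conditions: 18, Mg, THF, 0 °C; (+)-Ipc2BOMe (from (−)-α-pinene), Et2O, −78 °C to rt; 17, Et2O, −78 °C; pH 7 buffer (NaH2PO4/Na2HPO4), 30% H2O2, 0 °C
Reagents that add atoms: none
Why: Brown asymmetric methallylboration through a closed chair transition state, the reagent delivering the methallyl group to the Re face of the aldehyde under reagent control to set C8 as R, while the neutral borane does not enolise the sensitive aldehyde.

Step 10
Reactants: 21 homoallylic alcohol
Product: 22 (4R,5R)-4-[(R)-1-hydroxy-3-methylbut-3-en-1-yl]-5-[(R,E)-4-hydroxy-2-methylhexa-1,5-dien-1-yl]dihydrofuran-2(3H)-one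
Conditions: HF·pyridine, pyridine, THF, 0 °C to rt
Reagents that add atoms: none
Why: Fluoride cleavage of the secondary TBS ether under buffered, mildly acidic conditions, which neither let the free C8 hydroxyl attack the lactone nor ionise the allylic C6–O bond.

Step 11
Reactants: 22 seco-diol; 23 dichlorodiisopropylsilane
Product: 25 (2R,6R,7S,8R)-2,8-O-diisopropylsilylene-11,13-dihydro seco-1,10 lactone, via chlorosilyl ether 24 (not isolated)
Conditions: 23 (1.05 equiv, syringe pump), imidazole, DMAP (cat.), CH2Cl2/DMF, 0.002 M, 0 °C to rt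
Reagents that add atoms: none
Why: Cyclic silylene formation by stepwise bis-silylation of a diol with a dichlorosilane, the less hindered allylic C2 hydroxyl reacting first and the chlorosilyl ether closing onto O8 at high dilution; the ten-membered ring (Si, O2, C2–C8, O8) resembles a germacranolide with longer Si–O bonds in place of C1=C10–C9, so its strain should be modest.

Step 12
Reactants: 25 silylene lactone
Product: 28 (2R,6R,7S,8R)-2,8-O-diisopropylsilylene seco-1,10 diene α-methylene lactone, via Mannich base 26 (not isolated), via methiodide 27 (not isolated)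
Conditions: LDA (LiN(iPr)2), THF, −78 °C; CH2=NMe2+ I−, −78 °C to rt; MeI, THF, rt; aq. NaHCO3, CH2Cl2, rt
Reagents that add atoms: Eschenmoser's salt, C=[N+](C)C.[I-]
Why: α-Methylenation of the lactone by Mannich reaction of its lithium enolate with Eschenmoser's salt, quaternisation and elimination of trimethylamine; the silylene masks both hydroxyls, and C7 is safe because enolisation is at C11.

Step 13
Reactants: 28 cyclic silylene diene
Product: 29 (2R,6R,7S,8R)-2,8-O-diisopropylsilylene-bridged (1(10)Z,4E)-germacra-1(10),4,11(13)-trien-12,6-olide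
Conditions: second-generation Grubbs catalyst RuCl2(=CHPh)(PCy3)(H2IMes) (10–15 mol%, in portions), 1,4-benzoquinone (20 mol%), toluene, 0.001 M, 80 °C, argon sparge
Reagents that add atoms: none
Why: Ring-closing olefin metathesis: the ruthenium benzylidene exchanges with the monosubstituted C1 vinyl group, and the resulting alkylidene undergoes intramolecular [2+2] cycloaddition and cycloreversion with the C10 isopropenyl group, expelling ethylene. The closest known reaction type is temporary silicon-tethered ring-closing metathesis of bis(alkoxy)silanes built from an allylic and a homoallylic alcohol, which gives Z olefins in 1,3-dioxa-2-silacyclooct-5-enes. Two rings close in this one event: the eight-membered siloxane (Si, O2, C2, C1, C10, C9, C8, O8) by direct ring-closing metathesis of the tethered diene, and the ten-membered carbocycle C1–C10 because C2 and C8 are already joined through C3–C7. No stereocentre is formed. The step needs Z geometry at the trisubstituted olefin, which the eight-membered ring enforces because it cannot hold a trans double bond, the cis O2/O8 arrangement placing the vinyl and methallyl arms on the same side of the silylene ring. It also needs chemoselectivity: the E C4=C5 olefin is trisubstituted and could only close a cyclobutene, the C11=C13 methylene could only be reached through a trans-cyclooctene-type ring, high dilution suppresses bimolecular cross-metathesis, and benzoquinone intercepts ruthenium hydrides that would move the exocyclic methylene.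

Step 14
Reactants: 29 silylene-bridged germacranolide
Product: 30 (2R,6R,7R,8R)-2,8-dihydroxy-(1(10)Z,4E)-germacra-1(10),4,11(13)-trien-12,6-olide
Conditions: HF·pyridine, pyridine, THF, 0 °C
Reagents that add atoms: none
Why: Fluoride cleavage of both Si–O bonds of the dialkoxysilane with a buffered acidic fluoride source, which avoids conjugate addition to the α-methylene lactone and base-induced lactone migration to O8.

Step 15
Reactants: 30 2,8-diol
Product: 31 (2R,6R,7R,8R)-2-(tert-butyldimethylsilyloxy)-8-hydroxy-(1(10)Z,4E)-germacra-1(10),4,11(13)-trien-12,6-olide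
Conditions: TBSCl (1.1 equiv), imidazole, CH2Cl2, −20 to 0 °C
Reagents that add atoms: tert-butyldimethylsilyl chloride, CC(C)(C)[Si](C)(C)Cl
Why: Sterically controlled monosilylation, in which the allylic C2 hydroxyl (between a CH2 and an sp2 carbon) should react before the C8 hydroxyl next to the ring-fusion methine C7.

Step 16
Reactants: 32 methyl (S)-3-hydroxy-2-methylpropanoate (Roche ester)
Product: 33 methyl (S)-3-(tert-butyldimethylsilyloxy)-2-methylpropanoate
Conditions: TBSCl, imidazole, CH2Cl2, 0 °C to rt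
Reagents that add atoms: tert-butyldimethylsilyl chloride, CC(C)(C)[Si](C)(C)Cl
Why: Standard silylation of the primary alcohol, which leaves the α-stereocentre untouched.

Step 17
Reactants: 33 silylated Roche ester
Product: 34 (S)-3-(tert-butyldimethylsilyloxy)-2-methylpropanoic acid
Conditions: LiOH, THF/H2O, 0 °C to rt; then 1 M HCl to pH 4, 0 °C
Reagents that add atoms: lithium hydroxide, [Li+].[OH-]
Why: Saponification of the methyl ester under mild conditions at which the α-methyl stereocentre should not epimerise and the primary TBS ether survives.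

Step 18
Reactants: 31 C2 silyl ether; 34 silylated Roche acid
Product: 35 (2R,6R,7R,8R)-2-(tert-butyldimethylsilyloxy)-8-[(S)-3-(tert-butyldimethylsilyloxy)-2-methylpropanoyloxy]-(1(10)Z,4E)-germacra-1(10),4,11(13)-trien-12,6-olide
Conditions: DCC, DMAP (0.3 equiv), CH2Cl2, 0 °C to rt
Reagents that add atoms: none
Why: Steglich esterification of the remaining C8 hydroxyl, DMAP acyl transfer overcoming the hindrance next to C7 under conditions mild enough for the α-methylene lactone and the stereocentre of the acid.

Step 19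
Reactants: 35 bis-silyl ether
Product: 36 CNP0254953.1, (2R,6R,7R,8R)-2-hydroxy-8-[(S)-3-hydroxy-2-methylpropanoyloxy]-(1(10)Z,4E)-germacra-1(10),4,11(13)-trien-12,6-olide
Conditions: HF·pyridine, pyridine, THF, 0 °C to rt
Reagents that add atoms: none
Why: Global desilylation of the secondary allylic and the primary TBS ether with buffered HF, conditions under which neither ester should migrate and the Michael acceptor is untouched.

Compound list
1 | acrolein (prop-2-enal) | C=CC=O | starting material
2 | propargyl bromide (3-bromoprop-1-yne) | BrCC#C | starting material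
3 | allenylmagnesium bromide | C=C=C[Mg]Br | intermediate
4 | B-allenyldiisopinocampheylborane (Ipc from (−)-α-pinene) | C=C=CB([C@H]1C[C@H]2C[C@@H]([C@@H]1C)C2(C)C)[C@H]1C[C@H]2C[C@@H]([C@@H]1C)C2(C)C | intermediate
5 | (R)-hex-1-en-5-yn-3-ol | C#CC[C@@H](O)C=C | intermediate
6 | (R)-tert-butyl(hex-1-en-5-yn-3-yloxy)dimethylsilane | C#CC[C@@H](O[Si](C)(C)C(C)(C)C)C=C | intermediate
7 | dimethyl[(R,E)-4-(tert-butyldimethylsilyloxy)-2-methylhexa-1,5-dien-1-yl]alane | C[Al](C)/C=C(\C)C[C@@H](O[Si](C)(C)C(C)(C)C)C=C | intermediate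
8 | lithium butyl(dimethyl)[(R,E)-4-(tert-butyldimethylsilyloxy)-2-methylhexa-1,5-dien-1-yl]aluminate | [Li+].CCCC[Al-](C)(C)/C=C(\C)C[C@@H](O[Si](C)(C)C(C)(C)C)C=C | intermediate
9 | (R,E)-5-(tert-butyldimethylsilyloxy)-3-methylhepta-2,6-dien-1-ol | OC/C=C(\C)C[C@@H](O[Si](C)(C)C(C)(C)C)C=C | intermediate
10 | (R,E)-5-(tert-butyldimethylsilyloxy)-3-methylhepta-2,6-dienal (C1–C6 enal) | O=C/C=C(\C)C[C@@H](O[Si](C)(C)C(C)(C)C)C=C | intermediate
11 | (S)-4-benzyloxazolidin-2-one | O=C1N[C@@H](Cc2ccccc2)CO1 | starting material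
12 | methyl 4-chloro-4-oxobutanoate | COC(=O)CCC(Cl)=O | starting material
13 | methyl 4-[(S)-4-benzyl-2-oxooxazolidin-3-yl]-4-oxobutanoate | COC(=O)CCC(=O)N1[C@@H](Cc2ccccc2)COC1=O | intermediate
14 | methyl (3S,4R,5E,8R)-3-[(S)-4-benzyl-2-oxooxazolidine-3-carbonyl]-8-(tert-butyldimethylsilyloxy)-4-hydroxy-6-methyldeca-5,9-dienoate (syn-aldol hydroxy ester) | COC(=O)C[C@H](C(=O)N1[C@@H](Cc2ccccc2)COC1=O)[C@H](O)/C=C(\C)C[C@@H](O[Si](C)(C)C(C)(C)C)C=C | intermediate
15 | (S)-4-benzyl-3-[(2R,3S)-2-[(R,E)-4-(tert-butyldimethylsilyloxy)-2-methylhexa-1,5-dien-1-yl]-5-oxotetrahydrofuran-3-carbonyl]oxazolidin-2-one (trans lactone imide) | O=C1C[C@H](C(=O)N2[C@@H](Cc3ccccc3)COC2=O)[C@@H](/C=C(\C)C[C@@H](O[Si](C)(C)C(C)(C)C)C=C)O1 | intermediate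
16 | (4R,5R)-4-(hydroxymethyl)-5-[(R,E)-4-(tert-butyldimethylsilyloxy)-2-methylhexa-1,5-dien-1-yl]dihydrofuran-2(3H)-one | O=C1C[C@H](CO)[C@@H](/C=C(\C)C[C@@H](O[Si](C)(C)C(C)(C)C)C=C)O1 | intermediate
17 | (2R,3S)-2-[(R,E)-4-(tert-butyldimethylsilyloxy)-2-methylhexa-1,5-dien-1-yl]-5-oxotetrahydrofuran-3-carbaldehyde | O=C1C[C@H](C=O)[C@@H](/C=C(\C)C[C@@H](O[Si](C)(C)C(C)(C)C)C=C)O1 | intermediate
18 | 3-chloro-2-methylprop-1-ene | CC(=C)CCl | starting material
19 | (2-methylallyl)magnesium chloride | CC(=C)C[Mg]Cl | intermediate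
20 | B-(2-methylallyl)diisopinocampheylborane (Ipc from (−)-α-pinene) | CC(=C)CB([C@H]1C[C@H]2C[C@@H]([C@@H]1C)C2(C)C)[C@H]1C[C@H]2C[C@@H]([C@@H]1C)C2(C)C | intermediate
21 | (4R,5R)-4-[(R)-1-hydroxy-3-methylbut-3-en-1-yl]-5-[(R,E)-4-(tert-butyldimethylsilyloxy)-2-methylhexa-1,5-dien-1-yl]dihydrofuran-2(3H)-one | O=C1C[C@H]([C@H](O)CC(C)=C)[C@@H](/C=C(\C)C[C@@H](O[Si](C)(C)C(C)(C)C)C=C)O1 | intermediate
22 | (4R,5R)-4-[(R)-1-hydroxy-3-methylbut-3-en-1-yl]-5-[(R,E)-4-hydroxy-2-methylhexa-1,5-dien-1-yl]dihydrofuran-2(3H)-one (seco-1,10 2,8-diol) | O=C1C[C@H]([C@H](O)CC(C)=C)[C@@H](/C=C(\C)C[C@@H](O)C=C)O1 | intermediate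
23 | dichlorodiisopropylsilane | CC(C)[Si](Cl)(Cl)C(C)C | starting material
24 | 2-O-(chlorodiisopropylsilyl) ether of diol 22 | O=C1C[C@H]([C@H](O)CC(C)=C)[C@@H](/C=C(\C)C[C@@H](O[Si](Cl)(C(C)C)C(C)C)C=C)O1 | intermediate
25 | (2R,6R,7S,8R)-2,8-O-diisopropylsilylene-11,13-dihydro seco-1,10 lactone (ten-membered cyclic silylene; vinyl on C2, 2-methylallyl on C8) | C1C(=O)O[C@@H]2/C=C(\C)C[C@H](C=C)O[Si](C(C)C)(C(C)C)O[C@H](CC(C)=C)[C@@H]12 | intermediate
26 | 13-(dimethylamino) Mannich base of 25 (aminomethyl on C11, trans to C8) | CN(C)C[C@@H]1C(=O)O[C@@H]2/C=C(\C)C[C@H](C=C)O[Si](C(C)C)(C(C)C)O[C@H](CC(C)=C)[C@@H]12 | intermediate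
27 | trimethylammonium iodide (methiodide) of 26 | C[N+](C)(C)C[C@@H]1C(=O)O[C@@H]2/C=C(\C)C[C@H](C=C)O[Si](C(C)C)(C(C)C)O[C@H](CC(C)=C)[C@@H]12.[I-] | intermediate
28 | (2R,6R,7S,8R)-2,8-O-diisopropylsilylene seco-1,10 diene α-methylene lactone (key-step precursor) | C=C1C(=O)O[C@@H]2/C=C(\C)C[C@H](C=C)O[Si](C(C)C)(C(C)C)O[C@H](CC(C)=C)[C@@H]12 | intermediate
29 | (2R,6R,7S,8R)-2,8-O-diisopropylsilylene-bridged (1(10)Z,4E)-germacra-1(10),4,11(13)-trien-12,6-olide (key-step product) | C=C1C(=O)O[C@@H]2/C=C(\C)C[C@@H](O[Si]3(C(C)C)C(C)C)/C=C(/C)C[C@@H](O3)[C@@H]12 | intermediate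
30 | (2R,6R,7R,8R)-2,8-dihydroxy-(1(10)Z,4E)-germacra-1(10),4,11(13)-trien-12,6-olide | C=C1C(=O)O[C@@H]2/C=C(\C)C[C@@H](O)/C=C(/C)C[C@@H](O)[C@@H]12 | intermediate
31 | (2R,6R,7R,8R)-2-(tert-butyldimethylsilyloxy)-8-hydroxy-(1(10)Z,4E)-germacra-1(10),4,11(13)-trien-12,6-olide | C=C1C(=O)O[C@@H]2/C=C(\C)C[C@@H](O[Si](C)(C)C(C)(C)C)/C=C(/C)C[C@@H](O)[C@@H]12 | intermediate
32 | methyl (S)-3-hydroxy-2-methylpropanoate (Roche ester) | COC(=O)[C@@H](C)CO | starting material
33 | methyl (S)-3-(tert-butyldimethylsilyloxy)-2-methylpropanoate | COC(=O)[C@@H](C)CO[Si](C)(C)C(C)(C)C | intermediate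
34 | (S)-3-(tert-butyldimethylsilyloxy)-2-methylpropanoic acid | OC(=O)[C@@H](C)CO[Si](C)(C)C(C)(C)C | intermediate
35 | (2R,6R,7R,8R)-2-(tert-butyldimethylsilyloxy)-8-[(S)-3-(tert-butyldimethylsilyloxy)-2-methylpropanoyloxy]-(1(10)Z,4E)-germacra-1(10),4,11(13)-trien-12,6-olide | C=C1C(=O)O[C@@H]2/C=C(\C)C[C@@H](O[Si](C)(C)C(C)(C)C)/C=C(/C)C[C@@H](OC(=O)[C@@H](C)CO[Si](C)(C)C(C)(C)C)[C@@H]12 | intermediate
36 | CNP0254953.1, (2R,6R,7R,8R)-2-hydroxy-8-[(S)-3-hydroxy-2-methylpropanoyloxy]-(1(10)Z,4E)-germacra-1(10),4,11(13)-trien-12,6-olide | C=C1C(=O)O[C@@H]2/C=C(\C)C[C@@H](O)/C=C(/C)C[C@@H](OC(=O)[C@@H](C)CO)[C@@H]12 | target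

Total step count: 19. Longest linear sequence: 16 steps (steps 1–4, 6–15, 18 and 19); step 5 and steps 16–17 are side branches.

Steps most likely to fail

Step 13 (ring-closing metathesis). Bimolecular cross-metathesis at the C1 vinyl group may outrun closure onto the hindered isopropenyl group. The acrylate-type C11=C13 olefin may also consume carbene or migrate into the lactone ring under ruthenium hydride catalysis. The fallback exchanges the order of methylenation and metathesis. It sets out from silylene lactone 25, which is cyclised with the same catalyst and dilution to the 11,13-dihydro silylene-bridged germacranolide F1. F1 is then methylenated by the established late-stage sequence for dihydro germacranolides: LDA and Eschenmoser's salt give the Mannich base F2, MeI gives its methiodide F3, and NaHCO3 eliminates trimethylamine. The route is rejoined at 29.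

Step 11 (ten-membered silylene closure). Intermolecular silylation may give open-chain or dimeric siloxanes instead of the ring. The fallback forms the two Si–O bonds by different reactions. It sets out from diol 22, which is monosilylated with chlorodiisopropylsilane (iPr2SiHCl, imidazole, CH2Cl2, −78 °C) to the hydridosilyl ether F4. Either hydroxyl may react, since both regioisomers lead to the same ring; the C2 isomer is drawn. F4 is closed by B(C6F5)3-catalysed dehydrogenative Si–O coupling at high dilution, which can only proceed within one molecule once a single Si–H is present. The route is rejoined at 25.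

Step 9 (methallylboration). Reagent control may be eroded by the α-stereocentre C7 in a mismatched pairing, and the β-acyloxy aldehyde may lose the lactone carboxylate by E1cB elimination during the slow addition. The fallback separates carbon–carbon bond formation from stereocontrol. It sets out from aldehyde 17, which is methallylated without stereocontrol under aqueous zinc Barbier conditions (18, Zn, THF/aq. NH4Cl) to the C8-epimeric homoallylic alcohols F5. These are oxidised with Dess–Martin periodinane to the methallyl ketone F6. F6 is reduced with (S)-Me-CBS oxazaborolidine and catecholborane at −78 °C (Corey–Bakshi–Shibata reduction, hydride to the Si face of the ketone). The route is rejoined at 21.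

Further compounds
F1 | step 13 | (2R,6R,7S,8R)-2,8-O-diisopropylsilylene-bridged 11,13-dihydro-(1(10)Z,4E)-germacra-1(10),4-dien-12,6-olide | C1C(=O)O[C@@H]2/C=C(\C)C[C@@H](O[Si]3(C(C)C)C(C)C)/C=C(/C)C[C@@H](O3)[C@@H]12
F2 | step 13 | 13-(dimethylamino) Mannich base of F1 | CN(C)C[C@@H]1C(=O)O[C@@H]2/C=C(\C)C[C@@H](O[Si]3(C(C)C)C(C)C)/C=C(/C)C[C@@H](O3)[C@@H]12
F3 | step 13 | trimethylammonium iodide (methiodide) of F2 | C[N+](C)(C)C[C@@H]1C(=O)O[C@@H]2/C=C(\C)C[C@@H](O[Si]3(C(C)C)C(C)C)/C=C(/C)C[C@@H](O3)[C@@H]12.[I-]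
F4 | step 11 | 2-O-(diisopropylsilyl) ether of diol 22 | O=C1C[C@H]([C@H](O)CC(C)=C)[C@@H](/C=C(\C)C[C@@H](O[SiH](C(C)C)C(C)C)C=C)O1
F5 | step 9 | C8-epimeric mixture of homoallylic alcohol 21 | O=C1C[C@H](C(O)CC(C)=C)[C@@H](/C=C(\C)C[C@@H](O[Si](C)(C)C(C)(C)C)C=C)O1
F6 | step 9 | (4S,5R)-4-(3-methylbut-3-enoyl)-5-[(R,E)-4-(tert-butyldimethylsilyloxy)-2-methylhexa-1,5-dien-1-yl]dihydrofuran-2(3H)-one | O=C1C[C@H](C(=O)CC(C)=C)[C@@H](/C=C(\C)C[C@@H](O[Si](C)(C)C(C)(C)C)C=C)O1
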